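**Assumption:** natural (−)-sclareol (5S,8R,9R,10S,13R) is the starting material; the target SMILES decodes to the normal labdane configuration (5S,9R,10S; 5α-H, 9α-H, 10β-CH3; 13E), which sclareol already carries.

## Retrosynthetic overview

1. Acid 11 ⇒ enal 10 (aldehyde to acid) ⇒ Δ7 alkene 6 with C17 still a methyl: the C17–O bond comes from an SeO2 ene reaction followed by a [2,3]-sigmatropic shift.
2. 6 ⇒ 8α,15-diester 5 by loss of the tertiary C8 acyloxy group toward C7.
3. 5 ⇒ tertiary allylic diester 4: the C15–O bond and the 13E alkene come from a [3,3]-sigmatropic 1,3-acyloxy shift; 4 ⇒ sclareol 1 + isobutyryl chloride 2.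
4. Ring order: no ring is formed. Rings A and B (trans-decalin with C5, C9, C10) are bought intact in sclareol; the C8 and C13 carbinol centres are converted into the two alkenes.

## Route

**Step 1**

Reactants: 1 (−)-sclareol; 2 isobutyryl chloride

Product: 4 (13R)-labd-14-ene-8α,13-diyl bis(2-methylpropanoate), via dilithium dialkoxide 3 (not isolated)

Conditions: n-BuLi (2.2 equiv), THF, −78 → 0 °C; then 2 (3 equiv), 0 °C → rt

Reagents that add atoms: isobutyryl chloride (2), `CC(C)C(=O)Cl`

Why: O-acylation of the two pre-formed tertiary lithium alkoxides by the acid chloride (alkoxide acylation) esterifies both hindered hydroxyls without ionising the tertiary allylic centre, so C8 and C13 keep their configuration and the C8 ester later prevents cyclic-ether formation onto the allyl unit.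

**Step 2**

Reactants: 4 (13R)-labd-14-ene-8α,13-diyl bis(2-methylpropanoate)

Product: 5 (13E)-labd-13-ene-8α,15-diyl bis(2-methylpropanoate)

Conditions: PdCl2(MeCN)2 (5 mol %), THF, rt, 16 h

Reagents that add atoms: none

Why: Overman-type divalent-palladium-catalysed [3,3]-sigmatropic rearrangement of the tertiary allylic ester (through a six-membered 1,3-dioxan-2-ylium palladium intermediate) forms the C15–O bond and runs downhill to the primary ester with a trisubstituted alkene; the chair-like intermediate with the large C12 chain equatorial favours 13E (probably only about 2–4:1, the 13Z isomer being removed on AgNO3-impregnated silica), the non-allylic C8 ester is inert, and no stereocentre is created because C13 becomes sp2.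

**Step 3**

Reactants: 5 (13E)-labd-13-ene-8α,15-diyl bis(2-methylpropanoate)

Product: 6 (13E)-labda-7,13-dien-15-yl 2-methylpropanoate

Conditions: p-TsOH·H2O (10 mol %), toluene, 70 °C, 1–2 h

Reagents that add atoms: none

Why: acid-catalysed alkyl–oxygen ionisation of the tertiary C8 ester (E1 elimination), accelerated by relief of the 1,3-diaxial C17/C20 methyl interaction, gives the C8 cation, which loses the axial 7α-H to give the Δ7 alkene as the expected main isomer (exocyclic 8(17) alkene is re-protonated and funnelled to Δ7, the minor Δ8(9) isomer is separated on AgNO3-impregnated silica), while the primary allylic ester should ionise much more slowly under catalytic acid in toluene and C5, C9 and C10 are untouched.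

**Step 4**

Reactants: 6 (13E)-labda-7,13-dien-15-yl 2-methylpropanoate

Product: 10 (13E)-17-oxolabda-7,13-dien-15-yl 2-methylpropanoate, via allylseleninic acid 7 (not isolated), via selenium ester 8 (not isolated), via allylic alcohol 9 (not isolated)

Conditions: SeO2 (1.5 equiv), 1,4-dioxane (trace H2O), reflux, 3 h

Reagents that add atoms: SeO2 (selenium dioxide), `O=[Se]=O`

Why: Riley oxidation, in which SeO2 undergoes an ene reaction at the electron-rich ring alkene (Se to C7, H taken from the C17 methyl at the more substituted terminus) and allylseleninic acid 7 undergoes the [2,3]-sigmatropic shift that forms the C17–O bond and returns the double bond to C7–C8; hydrolysis of 8 gives alcohol 9, which SeO2 oxidises on to the conjugated enal, while the side-chain alkene is deactivated by its allylic ester oxygen and the transient C7 stereocentre disappears.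

**Step 5**

Reactants: 10 (13E)-17-oxolabda-7,13-dien-15-yl 2-methylpropanoate

Product: 11 (13E)-15-(2-methylpropanoyloxy)labda-7,13-dien-17-oic acid (target)

Conditions: NaClO2 (3 equiv), NaH2PO4 (3 equiv), 2-methyl-2-butene (10 equiv), t-BuOH/H2O 4:1, rt

Reagents that add atoms: NaClO2 (sodium chlorite), `[Na+].[O-]Cl=O`

Why: Pinnick oxidation with buffered chlorite converts the conjugated aldehyde to the acid without touching either alkene (2-methyl-2-butene scavenges HOCl), the ester or the γ-stereocentre C9.

## Compound list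

```
1 | (−)-sclareol, (13R)-labd-14-ene-8α,13-diol (5S,8R,9R,10S,13R; 5α-H, 9α-H, 10β-CH3, 8α-OH) | C=C[C@](C)(O)CC[C@H]1[C@](C)(O)CC[C@H]2C(C)(C)CCC[C@]12C | starting material
2 | isobutyryl chloride (2-methylpropanoyl chloride) | CC(C)C(=O)Cl | starting material
3 | dilithium (13R)-labd-14-ene-8α,13-diolate (not isolated) | C=C[C@](C)([O-])CC[C@H]1[C@](C)([O-])CC[C@H]2C(C)(C)CCC[C@]12C.[Li+].[Li+] | intermediate
4 | (13R)-labd-14-ene-8α,13-diyl bis(2-methylpropanoate) | C=C[C@](C)(OC(=O)C(C)C)CC[C@H]1[C@](C)(OC(=O)C(C)C)CC[C@H]2C(C)(C)CCC[C@]12C | intermediate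
5 | (13E)-labd-13-ene-8α,15-diyl bis(2-methylpropanoate) | C/C(=C\COC(=O)C(C)C)CC[C@H]1[C@](C)(OC(=O)C(C)C)CC[C@H]2C(C)(C)CCC[C@]12C | intermediate
6 | (13E)-labda-7,13-dien-15-yl 2-methylpropanoate (5α-H, 9α-H, 10β-CH3) | C/C(=C\COC(=O)C(C)C)CC[C@H]1C(C)=CC[C@H]2C(C)(C)CCC[C@]12C | intermediate
7 | (13E)-15-(2-methylpropanoyloxy)labda-8(17),13-diene-7α-seleninic acid (ene adduct, not isolated) | C/C(=C\COC(=O)C(C)C)CC[C@H]1C(=C)[C@H]([Se](=O)O)C[C@H]2C(C)(C)CCC[C@]12C | intermediate
8 | (13E)-17-(hydroxyselanyloxy)labda-7,13-dien-15-yl 2-methylpropanoate (divalent-selenium ester from the [2,3] shift, not isolated) | C/C(=C\COC(=O)C(C)C)CC[C@H]1C(CO[Se]O)=CC[C@H]2C(C)(C)CCC[C@]12C | intermediate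
9 | (13E)-17-hydroxylabda-7,13-dien-15-yl 2-methylpropanoate (not isolated) | C/C(=C\COC(=O)C(C)C)CC[C@H]1C(CO)=CC[C@H]2C(C)(C)CCC[C@]12C | intermediate
10 | (13E)-17-oxolabda-7,13-dien-15-yl 2-methylpropanoate | C/C(=C\COC(=O)C(C)C)CC[C@H]1C(C=O)=CC[C@H]2C(C)(C)CCC[C@]12C | intermediate
11 | (13E)-15-(2-methylpropanoyloxy)labda-7,13-dien-17-oic acid, (1R,4aS,8aS)-5,5,8a-trimethyl-1-[(3E)-3-methyl-5-(2-methylpropanoyloxy)pent-3-en-1-yl]-1,4,4a,5,6,7,8,8a-octahydronaphthalene-2-carboxylic acid | C/C(=C\COC(=O)C(C)C)CC[C@H]1C(C(=O)O)=CC[C@H]2C(C)(C)CCC[C@]12C | target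
```

## Step count and risks

Total steps: 5. Longest linear sequence: 5 (fully linear from sclareol).

**Step 2 (E/Z ratio, and rate with the branched ester).** The methyl and CH2 substituents on C13 differ little in size, so the 13E preference may be modest and the isobutyrates may rearrange slowly. The fallback sets out from 1 and comes back at 6. Sclareol is bis-acetylated (AcCl, PhNMe2, CH2Cl2) to (13R)-labd-14-ene-8α,13-diyl diacetate F1. The same PdCl2(MeCN)2 rearrangement, well established for this diacetate, gives (13E)-labd-13-ene-8α,15-diyl diacetate F2. K2CO3 in MeOH cleaves only the primary allylic acetate to (13E)-8α-acetoxylabd-13-en-15-ol F3, where the E and Z alcohols separate readily on silica. Acylation with 2 and pyridine gives (13E)-8α-acetoxylabd-13-en-15-yl 2-methylpropanoate F4, and the acid elimination of step 3 (now losing acetic acid) delivers 6.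

**Step 3 (regiochemistry of the elimination and survival of the allylic ester).** The acid may give too much Δ8(9) or 8(17) alkene, or ionise the side-chain ester. The fallback sets out from 5 and comes back at 10, and makes the regiochemistry irrelevant. Buffered thermolysis (NaHCO3, DMSO, 150 °C) removes the C8 ester under non-acidic conditions, giving mainly (13E)-labda-8(17),13-dien-15-yl 2-methylpropanoate F5. Catalytic SeO2 with t-BuOOH (CH2Cl2, rt) oxidises its exocyclic alkene by ene reaction and [2,3] shift to (13E)-7α-hydroxylabda-8(17),13-dien-15-yl 2-methylpropanoate F6; any 6 present is converted by the same reagent directly into alcohol 9. The heptavalent-rhenium catalyst Ph3SiOReO3 (Et2O, 0 °C) then transposes F6 by [3,3] shift of its perrhenate ester to the primary allylic alcohol 9 with the ring double bond at C7–C8. Here 9 is isolated, and MnO2 in CH2Cl2 oxidises it to 10.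

**Step 4 (chemoselectivity and over-oxidation with stoichiometric SeO2 at reflux).** Competing attack at C12/C16 of the side chain or tarry selenium by-products would lower the yield. The fallback sets out from 6 and comes back at 10, splitting the oxidation into two separately controlled events. Catalytic SeO2 (0.3 equiv) with t-BuOOH and a little salicylic acid in CH2Cl2 at rt stops at the allylic alcohol 9, which is isolated and purified. A selenium-free allylic oxidation with MnO2 in CH2Cl2 then gives 10. No new compound is involved.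

## Further compounds

```
F1 | step 2 | (13R)-labd-14-ene-8α,13-diyl diacetate (sclareol diacetate) | C=C[C@](C)(OC(C)=O)CC[C@H]1[C@](C)(OC(C)=O)CC[C@H]2C(C)(C)CCC[C@]12C
F2 | step 2 | (13E)-labd-13-ene-8α,15-diyl diacetate | C/C(=C\COC(C)=O)CC[C@H]1[C@](C)(OC(C)=O)CC[C@H]2C(C)(C)CCC[C@]12C
F3 | step 2 | (13E)-8α-acetoxylabd-13-en-15-ol | C/C(=C\CO)CC[C@H]1[C@](C)(OC(C)=O)CC[C@H]2C(C)(C)CCC[C@]12C
F4 | step 2 | (13E)-8α-acetoxylabd-13-en-15-yl 2-methylpropanoate | C/C(=C\COC(=O)C(C)C)CC[C@H]1[C@](C)(OC(C)=O)CC[C@H]2C(C)(C)CCC[C@]12C
F5 | step 3 | (13E)-labda-8(17),13-dien-15-yl 2-methylpropanoate | C/C(=C\COC(=O)C(C)C)CC[C@H]1C(=C)CC[C@H]2C(C)(C)CCC[C@]12C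
F6 | step 3 | (13E)-7α-hydroxylabda-8(17),13-dien-15-yl 2-methylpropanoate | C/C(=C\COC(=O)C(C)C)CC[C@H]1C(=C)[C@H](O)C[C@H]2C(C)(C)CCC[C@]12C
F0 | step 4 | none | none
```
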